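Everything rests on building rings A and B together from a 2-pyrone. The diene carbons C3 to C6 of a 4-methoxy-5-naphthyl-2-pyrone become C7 (H), C6 (OMe), C5 (naphthyl) and C4a of ring A. The ring B atoms C4, C3, N and C1 form a tether from pyrone C6 to the alkyne C8a≡C8, whose end carries a pinacol boronate as latent C8 hydroxyl. Heating this precursor makes C4a–C8a and C7–C8 in one intramolecular [4+2] cycloaddition, and loss of CO2 aromatises ring A. Both stereocentres (1R,3R) are in place beforehand, from an (R)-3-aminobutanoate and from SN2 inversion of (S)-but-3-yn-2-ol.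

Key step: step 17

Assumption: the target SMILES fixes C1 and C3 (both R, methyl groups trans) but not the sense of the C5–naphthyl axis. That axis is therefore treated as an uncontrolled extra stereogenic element, and its two rotamers (diastereomers) are separated after the last step.

Design remark: nitrogen carries a methyl carbamate, which is thermally inert, non-basic, planar and the later source of N-CH3. Boron is attached last, without strong base, because the pyrone C6 methylene is acidic and lies β to the carbamate nitrogen.

**Naphthalene fragment**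

Step 1
Reactants: 1 2-bromo-5-methoxybenzaldehyde; 2 dimethyl succinate
Product: 3 (E)-4-(2-bromo-5-methoxyphenyl)-3-(methoxycarbonyl)but-3-enoic acid
Conditions: NaOMe, MeOH, reflux; then aq. HCl
Reagents that add atoms: none
Why: Stobbe condensation, in which the succinate enolate adds to the non-enolisable aldehyde, the alkoxide lactonises and base-induced ring opening gives the (E)-half-ester with aryl and CH2CO2H cis, as the next ring closure requires.

Step 2
Reactants: 3 the Stobbe half-ester
Product: 4 methyl 4-acetoxy-8-bromo-5-methoxynaphthalene-2-carboxylate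
Conditions: Ac2O, NaOAc, reflux
Reagents that add atoms: acetic anhydride, CC(=O)OC(C)=O
Why: The mixed anhydride undergoes intramolecular Friedel-Crafts acylation at the only free ortho position (activated by OMe, the other one blocked by bromine), and the naphthol tautomer is trapped as its acetate.

Step 3
Reactants: 4 the acetoxy naphthoate
Product: 6 methyl 8-bromo-4,5-dimethoxynaphthalene-2-carboxylate, via naphthol 5 (not isolated)
Conditions: K2CO3, MeOH, rt; solvent swap; MeI, K2CO3, DMF, rt
Reagents that add atoms: iodomethane, CI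
Why: Carbonate-mediated methanolysis uncovers the peri-naphthol and Williamson O-methylation caps it, while the methyl ester is degenerate toward methanol.

Step 4
Reactants: 6 the dimethoxy naphthoate
Product: 7 (8-bromo-4,5-dimethoxynaphthalen-2-yl)methanol
Conditions: LiAlH4, THF, 0 °C
Reagents that add atoms: none
Why: Hydride reduction of the ester at low temperature is much faster than any attack on the aryl bromide.

Step 5
Reactants: 7 the naphthylmethanol
Product: 9 1-bromo-4,5-dimethoxy-7-methylnaphthalene, via benzylic mesylate 8 (not isolated)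
Conditions: MsCl, Et3N, THF, 0 °C; then LiEt3BH, 0 °C to rt
Reagents that add atoms: methanesulfonyl chloride, CS(=O)(=O)Cl (its atoms stay only in intermediate 8)
Why: Sulfonate activation followed by SN2 hydride displacement deoxygenates the primary benzylic position, and the aryl bromide and aryl ethers are inert to LiEt3BH at this temperature.

Step 6
Reactants: 9 the bromonaphthalene; 10 (2-tert-butoxy-2-oxoethyl)zinc bromide (commercial solution)
Product: 11 tert-butyl 2-(4,5-dimethoxy-7-methylnaphthalen-1-yl)acetate
Conditions: Pd2(dba)3 (cat.), XPhos (cat.), THF, 60 °C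
Reagents that add atoms: none
Why: Negishi-type α-arylation with a Reformatsky reagent, in which zerovalent palladium inserts into C-Br, the neutral zinc enolate transmetalates and reductive elimination gives the arylacetate without strong base.

**Amine fragment**

Step 7
Reactants: 12 (S)-but-3-yn-2-ol
Product: 13 (S)-but-3-yn-2-yl methanesulfonate
Conditions: MsCl, Et3N, CH2Cl2, -20 to 0 °C; aqueous wash to remove chloride salts
Reagents that add atoms: methanesulfonyl chloride, CS(=O)(=O)Cl
Why: O-sulfonylation leaves the C-O bond untouched, so the (S) configuration is retained.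

Step 8
Reactants: 13 the (S)-mesylate; 14 tert-butyl (R)-3-aminobutanoate (free base, 2 equiv)
Product: 15 tert-butyl (3R)-3-{[(2R)-but-3-yn-2-yl]amino}butanoate
Conditions: K2CO3, MeCN, 55 °C, halide-free
Reagents that add atoms: none
Why: SN2 displacement of the secondary propargylic mesylate by the primary amine inverts the carbinol carbon to (R) (future C1), the absence of halide prevents a double inversion, the branched product resists a second alkylation, and C3 comes unchanged from the chiral pool.

Step 9
Reactants: 15 the secondary amine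
Product: 16 tert-butyl (3R)-3-{(methoxycarbonyl)[(2R)-but-3-yn-2-yl]amino}butanoate
Conditions: ClCO2Me, iPr2NEt, CH2Cl2, 0 °C to rt
Reagents that add atoms: methyl chloroformate, COC(=O)Cl
Why: N-acylation of the secondary amine with a chloroformate installs the robust methyl carbamate that later becomes N-methyl.

Step 10
Reactants: 16 the carbamate ester
Product: 17 (3R)-3-{(methoxycarbonyl)[(2R)-but-3-yn-2-yl]amino}butanoic acid
Conditions: TFA, CH2Cl2, 0 °C to rt
Reagents that add atoms: none
Why: Acidolysis of the tert-butyl ester (E1 loss of isobutene) uncovers the acid without base, so the β-carbamate cannot be eliminated and the methyl carbamate survives.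

**Union, pyrone and end game**

Step 11
Reactants: 17 the carbamate acid; 11 the tert-butyl arylacetate
Product: 20 tert-butyl (5R)-2-(4,5-dimethoxy-7-methylnaphthalen-1-yl)-5-{(methoxycarbonyl)[(2R)-but-3-yn-2-yl]amino}-3-oxohexanoate (C2 undefined), via acyl imidazolide 18 (not isolated), via lithium enolate 19 (not isolated)
Conditions: 17, CDI, THF, rt; separately 11, LiN(SiMe3)2 (2.1 equiv), THF, -78 °C; combine, -78 to -40 °C; AcOH quench
Reagents that add atoms: 1,1'-carbonyldiimidazole, O=C(n1ccnc1)n1ccnc1 (imidazolyl group of 18 only); lithium hexamethyldisilazide, [Li+].C[Si](C)(C)[N-][Si](C)(C)C (lithium of 19 only)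
Why: Crossed Claisen C-acylation, in which the stabilised arylacetate enolate attacks the reactive acyl imidazolide faster than it can enolise it, the second equivalent of base absorbs the imidazole N-H, and the new α-carbon does not matter because it ceases to be a stereocentre in the next step.

Step 12
Reactants: 20 the β-keto ester
Product: 22 methyl N-[(2R)-but-3-yn-2-yl]-N-[(2R)-5-(4,5-dimethoxy-7-methylnaphthalen-1-yl)-4-oxopentan-2-yl]carbamate, via β-keto acid 21 (not isolated)
Conditions: TFA, anisole, CH2Cl2, rt; then toluene, 80 °C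
Reagents that add atoms: none
Why: tert-Butyl ester acidolysis followed by decarboxylation of the β-keto acid through its cyclic six-membered transition state gives the naphthylmethyl ketone without base, leaving C1, C3, carbamate and alkyne untouched.

Step 13
Reactants: 22 the naphthylmethyl ketone
Product: 23 methyl N-[(2R)-but-3-yn-2-yl]-N-[(2R,4Z)-5-(4,5-dimethoxy-7-methylnaphthalen-1-yl)-4-(trimethylsilyloxy)pent-4-en-2-yl]carbamate
Conditions: TMSOTf, Et3N, CH2Cl2, 0 °C; pentane extraction, no aqueous acid
Reagents that add atoms: trimethylsilyl triflate, C[Si](C)(C)OS(=O)(=O)C(F)(F)F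
Why: Soft enolisation removes the more acidic benzylic proton and gives the aryl-conjugated silyl enol ether, which avoids the enolate on the nitrogen side that could expel the carbamate.

Step 14
Reactants: 23 the silyl enol ether; 24 malonyl dichloride
Product: 25 methyl N-[(2R)-but-3-yn-2-yl]-N-{(2R)-1-[5-(4,5-dimethoxy-7-methylnaphthalen-1-yl)-4-hydroxy-2-oxo-2H-pyran-6-yl]propan-2-yl}carbamate
Conditions: Et2O, -78 °C to rt
Reagents that add atoms: none
Why: Known pyrone annulation of silyl enol ethers with malonyl dichloride, in which C-acylation at the benzylic enol carbon (future C5) and then O-acylation by the enolised ketone close the 4-hydroxy-2-pyrone.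

Step 15
Reactants: 25 the 4-hydroxy-2-pyrone
Product: 26 methyl N-[(2R)-but-3-yn-2-yl]-N-{(2R)-1-[5-(4,5-dimethoxy-7-methylnaphthalen-1-yl)-4-methoxy-2-oxo-2H-pyran-6-yl]propan-2-yl}carbamate
Conditions: Me2SO4, K2CO3, acetone, rt
Reagents that add atoms: dimethyl sulfate, COS(=O)(=O)OC
Why: O-alkylation of the acidic vinylogous acid under these conditions is the standard entry to 4-methoxy-2-pyrones, and carbonate is too weak to deprotonate the C6 methylene.

Step 16
Reactants: 26 the terminal alkyne pyrone
Product: 27 methyl N-[(2R)-4-(4,4,5,5-tetramethyl-1,3,2-dioxaborolan-2-yl)but-3-yn-2-yl]-N-{(2R)-1-[5-(4,5-dimethoxy-7-methylnaphthalen-1-yl)-4-methoxy-2-oxo-2H-pyran-6-yl]propan-2-yl}carbamate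
Conditions: (CAAC)CuOTf [CAAC = 1-(2,6-diisopropylphenyl)-3,3-diethyl-5,5-dimethylpyrrolidin-2-ylidene] (2.5 mol %), Et3N (5 mol %), HBpin (1.1 equiv), toluene, rt; filtration through dry Celite, used at once
Reagents that add atoms: pinacolborane, CC1(C)OBOC1(C)C
Why: Catalytic dehydrogenative C(sp)-H borylation, in which a monovalent copper acetylide formed with catalytic amine is borylated by HBpin and the copper hydride is protonated to H2, so that no strong base or nucleophile meets the pyrone.

Step 17
Reactants: 27 the pyrone-alkynylboronate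
Product: 29 methyl (1R,3R)-5-(4,5-dimethoxy-7-methylnaphthalen-1-yl)-6-methoxy-1,3-dimethyl-8-(4,4,5,5-tetramethyl-1,3,2-dioxaborolan-2-yl)-3,4-dihydroisoquinoline-2(1H)-carboxylate, via bridged lactone 28 (not isolated)
Conditions: 1,2-dichlorobenzene (0.01 M, dry, degassed), BHT (cat.), sealed vessel, 180-200 °C
Reagents that add atoms: none
Why: The pyrone diene (C3=C4-C5=C6) and the tethered alkynylboronate combine in a thermal intramolecular [4+2] cycloaddition to the 2-oxabicyclo[2.2.2]octadienone 28, which expels CO2 by retro-[4+2] and thereby makes the sequence irreversible. The closest known reactions are the intramolecular 2-pyrone/alkyne Diels-Alder benzannulation and the intermolecular 2-pyrone/alkynylboronate synthesis of aryl boronates. Ring B closes as the six-membered ring spanned by C4-C3-N-C1 when C4a-C8a forms (type 1 intramolecular mode, tether on the diene terminus), and ring A closes as the new carbocycle from four pyrone carbons and two alkyne carbons (C4a-C8a plus C7-C8), benzenoid after decarboxylation. No tetrahedral stereocentre is created, since the bridgeheads of 28 are flattened; C1 and C3 lie in the tether and are untouched, and the only new stereogenic element is the C5-naphthyl axis, for which no control is claimed. The selectivity needed is regiochemical (boron at C8, next to C7-H), and the tether length secures it by allowing only the pairing C8a/C4a and C8/C7, whatever the electronic preference of the partners. The planar carbamate nitrogen and the two α-methyl branches favour the folded conformer, and high dilution suppresses intermolecular reaction.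

Step 18
Reactants: 29 the C8 aryl boronate
Product: 30 methyl (1R,3R)-5-(4,5-dimethoxy-7-methylnaphthalen-1-yl)-8-hydroxy-6-methoxy-1,3-dimethyl-3,4-dihydroisoquinoline-2(1H)-carboxylate
Conditions: 30% aq. H2O2, NaOH, THF, 0 °C; aq. NH4Cl
Reagents that add atoms: hydrogen peroxide, OO
Why: Boronate oxidation, in which hydroperoxide adds to boron, the aryl group migrates from boron to oxygen at the same carbon and hydrolysis gives the C8 phenol, chemically distinct from the C6 methyl ether.

Step 19
Reactants: 30 the phenol carbamate
Product: 31 ancistrocongoline B, (1R,3R)-5-(4,5-dimethoxy-7-methylnaphthalen-1-yl)-6-methoxy-1,2,3-trimethyl-1,2,3,4-tetrahydroisoquinolin-8-ol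
Conditions: LiAlH4, THF, reflux; Rochelle salt work-up; preparative HPLC to part the two rotamers about the biaryl axis
Reagents that add atoms: none
Why: Exhaustive hydride reduction of the methyl carbamate (loss of methoxide, then reduction of the iminium ion) gives N-methyl without touching C1 or C3, the phenol being carried as its aluminate.

**Compound list**

1 | 2-bromo-5-methoxybenzaldehyde | COc1ccc(Br)c(C=O)c1 | starting material
2 | dimethyl succinate | COC(=O)CCC(=O)OC | starting material
3 | (E)-4-(2-bromo-5-methoxyphenyl)-3-(methoxycarbonyl)but-3-enoic acid | OC(=O)C/C(C(=O)OC)=C\c1cc(OC)ccc1Br | intermediate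
4 | methyl 4-acetoxy-8-bromo-5-methoxynaphthalene-2-carboxylate | COC(=O)c1cc(OC(C)=O)c2c(OC)ccc(Br)c2c1 | intermediate
5 | methyl 8-bromo-4-hydroxy-5-methoxynaphthalene-2-carboxylate (not isolated) | COC(=O)c1cc(O)c2c(OC)ccc(Br)c2c1 | intermediate
6 | methyl 8-bromo-4,5-dimethoxynaphthalene-2-carboxylate | COC(=O)c1cc(OC)c2c(OC)ccc(Br)c2c1 | intermediate
7 | (8-bromo-4,5-dimethoxynaphthalen-2-yl)methanol | OCc1cc(OC)c2c(OC)ccc(Br)c2c1 | intermediate
8 | (8-bromo-4,5-dimethoxynaphthalen-2-yl)methyl methanesulfonate (not isolated) | CS(=O)(=O)OCc1cc(OC)c2c(OC)ccc(Br)c2c1 | intermediate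
9 | 1-bromo-4,5-dimethoxy-7-methylnaphthalene | Cc1cc(OC)c2c(OC)ccc(Br)c2c1 | intermediate
10 | (2-tert-butoxy-2-oxoethyl)zinc bromide | CC(C)(C)OC(=O)C[Zn]Br | starting material
11 | tert-butyl 2-(4,5-dimethoxy-7-methylnaphthalen-1-yl)acetate | CC(C)(C)OC(=O)Cc1ccc(OC)c2c(OC)cc(C)cc12 | intermediate
12 | (S)-but-3-yn-2-ol | C[C@H](O)C#C | starting material
13 | (S)-but-3-yn-2-yl methanesulfonate | C[C@H](OS(C)(=O)=O)C#C | intermediate
14 | tert-butyl (R)-3-aminobutanoate | CC(C)(C)OC(=O)C[C@@H](C)N | starting material
15 | tert-butyl (3R)-3-{[(2R)-but-3-yn-2-yl]amino}butanoate | CC(C)(C)OC(=O)C[C@@H](C)N[C@H](C)C#C | intermediate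
16 | tert-butyl (3R)-3-{(methoxycarbonyl)[(2R)-but-3-yn-2-yl]amino}butanoate | CC(C)(C)OC(=O)C[C@@H](C)N(C(=O)OC)[C@H](C)C#C | intermediate
17 | (3R)-3-{(methoxycarbonyl)[(2R)-but-3-yn-2-yl]amino}butanoic acid | OC(=O)C[C@@H](C)N(C(=O)OC)[C@H](C)C#C | intermediate
18 | acyl imidazolide of 17 (not isolated) | O=C(C[C@@H](C)N(C(=O)OC)[C@H](C)C#C)n1ccnc1 | intermediate
19 | lithium enolate of 11 (not isolated) | [Li+].CC(C)(C)OC([O-])=Cc1ccc(OC)c2c(OC)cc(C)cc12 | intermediate
20 | tert-butyl (5R)-2-(4,5-dimethoxy-7-methylnaphthalen-1-yl)-5-{(methoxycarbonyl)[(2R)-but-3-yn-2-yl]amino}-3-oxohexanoate (C2 undefined) | CC(C)(C)OC(=O)C(C(=O)C[C@@H](C)N(C(=O)OC)[C@H](C)C#C)c1ccc(OC)c2c(OC)cc(C)cc12 | intermediate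
21 | β-keto acid corresponding to 20 (not isolated) | OC(=O)C(C(=O)C[C@@H](C)N(C(=O)OC)[C@H](C)C#C)c1ccc(OC)c2c(OC)cc(C)cc12 | intermediate
22 | methyl N-[(2R)-but-3-yn-2-yl]-N-[(2R)-5-(4,5-dimethoxy-7-methylnaphthalen-1-yl)-4-oxopentan-2-yl]carbamate | COC(=O)N([C@H](C)C#C)[C@H](C)CC(=O)Cc1ccc(OC)c2c(OC)cc(C)cc12 | intermediate
23 | (Z)-trimethylsilyl enol ether of 22 on the naphthyl side | COC(=O)N([C@H](C)C#C)[C@H](C)C/C(O[Si](C)(C)C)=C/c1ccc(OC)c2c(OC)cc(C)cc12 | intermediate
24 | malonyl dichloride | O=C(Cl)CC(=O)Cl | starting material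
25 | 4-hydroxy-2-pyrone with terminal alkyne tether | COC(=O)N([C@H](C)C#C)[C@H](C)Cc1oc(=O)cc(O)c1-c1ccc(OC)c2c(OC)cc(C)cc12 | intermediate
26 | 4-methoxy-2-pyrone with terminal alkyne tether | COC(=O)N([C@H](C)C#C)[C@H](C)Cc1oc(=O)cc(OC)c1-c1ccc(OC)c2c(OC)cc(C)cc12 | intermediate
27 | pyrone-alkynylboronate, precursor of the key step | COC(=O)N([C@H](C)C#CB1OC(C)(C)C(C)(C)O1)[C@H](C)Cc1oc(=O)cc(OC)c1-c1ccc(OC)c2c(OC)cc(C)cc12 | intermediate
28 | bridged lactone cycloadduct, 2-oxabicyclo[2.2.2]octa-5,7-dien-3-one, bridgeheads C4a and C7 undefined (not isolated) | O=C1OC23C[C@@H](C)N(C(=O)OC)[C@H](C)C2=C(B4OC(C)(C)C(C)(C)O4)C1C(OC)=C3c5ccc(OC)c6c(OC)cc(C)cc56 | intermediate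
29 | C8 pinacolboronate N-methoxycarbonyl tetrahydroisoquinoline, product of the key step | COc1cc(B3OC(C)(C)C(C)(C)O3)c2c(c1-c1ccc(OC)c3c(OC)cc(C)cc13)C[C@@H](C)N(C(=O)OC)[C@@H]2C | intermediate
30 | C8 phenol N-methoxycarbonyl tetrahydroisoquinoline | COc1cc(O)c2c(c1-c1ccc(OC)c3c(OC)cc(C)cc13)C[C@@H](C)N(C(=O)OC)[C@@H]2C | intermediate
31 | ancistrocongoline B | COc1cc(O)c2c(c1-c1ccc(OC)c3c(OC)cc(C)cc13)C[C@@H](C)N(C)[C@@H]2C | target

Total step count: 19. Longest linear sequence: 15 (steps 1-6, then 11-19).

**Steps most likely to fail**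

**Step 17.**
- Risk: the cycloaddition of the donor-substituted, sterically loaded pyrone may be slower than thermal protodeboronation of the alkynylboronate, or slower than vinylogous β-elimination of the carbamate from the C6 side chain.
- Fallback: lower the dienophile LUMO instead of raising the temperature. Setting out from 27, KHF2 in aqueous MeOH should give the potassium alkynyltrifluoroborate F1. Fluoride abstraction with BF3·OEt2 in 1,2-dichloroethane (rt to 60 °C) generates the alkynyldifluoroborane F2, a much stronger acceptor, as is known for trifluoroborate/2-pyrone benzannulations. The same tethered cycloaddition and CO2 loss then lead to the aryldifluoroborane F3. This is oxidised during work-up (H2O2, NaOH), and the route is rejoined at 30.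

**Step 16.**
- Risk: hydroboration of the triple bond or hydride delivery to the pyrone may compete with C-H borylation, and the boronate may be lost by protodeboronation on isolation.
- Fallback: stoichiometric metalation one stage earlier, where the pyrone protects itself as its anion. Setting out from 25, LDA (2.1 equiv, THF, -78 °C) removes first the 4-OH proton and then the acetylenic proton. The pyronate is neither electrophilic nor easily deprotonated at its C6 methylene. Trapping with iPrOBpin and quenching with anhydrous HCl in Et2O should give the 4-hydroxy-2-pyrone alkynylboronate F4. Neutral Mitsunobu O-methylation of F4 (MeOH, PPh3, DIAD, THF, 0 °C) comes back to the route at 27.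

**Step 14.**
- Risk: liberated HCl may protodesilylate the hindered enol ether, or O-acylation and self-condensation of malonyl dichloride may outrun C-acylation at the carbon that bears the bulky naphthyl group.
- Fallback: bring pyrone C2-C4 in from Meldrum's acid through an acylketene.
  - Setting out from 11, TFA gives the arylacetic acid F5.
  - DCC/DMAP coupling with Meldrum's acid gives the acyl Meldrum's acid F6.
  - Heating F6 with acetone in toluene gives the 6-(naphthylmethyl)dioxinone F7.
  - The lithium dienolate of F7 (LiN(SiMe3)2, THF, -78 °C) is acylated at the benzylic γ-carbon by imidazolide 18 (from 17) to give the keto-dioxinone F8.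
  - Thermolysis of F8 in toluene at 110 °C expels acetone, and the acylketene is captured by the ketone enol, so that the route is rejoined at 25, bypassing 20 to 23.

**Further compounds**

F1 | step 17 | potassium alkynyltrifluoroborate corresponding to 27 | [K+].COC(=O)N([C@H](C)C#C[B-](F)(F)F)[C@H](C)Cc1oc(=O)cc(OC)c1-c1ccc(OC)c2c(OC)cc(C)cc12
F2 | step 17 | alkynyldifluoroborane corresponding to 27 | COC(=O)N([C@H](C)C#CB(F)F)[C@H](C)Cc1oc(=O)cc(OC)c1-c1ccc(OC)c2c(OC)cc(C)cc12
F3 | step 17 | C8 aryldifluoroborane N-methoxycarbonyl tetrahydroisoquinoline | COc1cc(B(F)F)c2c(c1-c1ccc(OC)c3c(OC)cc(C)cc13)C[C@@H](C)N(C(=O)OC)[C@@H]2C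
F4 | step 16 | 4-hydroxy-2-pyrone alkynyl pinacolboronate | COC(=O)N([C@H](C)C#CB1OC(C)(C)C(C)(C)O1)[C@H](C)Cc1oc(=O)cc(O)c1-c1ccc(OC)c2c(OC)cc(C)cc12
F5 | step 14 | 2-(4,5-dimethoxy-7-methylnaphthalen-1-yl)acetic acid | OC(=O)Cc1ccc(OC)c2c(OC)cc(C)cc12
F6 | step 14 | 5-[2-(4,5-dimethoxy-7-methylnaphthalen-1-yl)acetyl]-2,2-dimethyl-1,3-dioxane-4,6-dione | CC1(C)OC(=O)C(C(=O)Cc2ccc(OC)c3c(OC)cc(C)cc23)C(=O)O1
F7 | step 14 | 6-[(4,5-dimethoxy-7-methylnaphthalen-1-yl)methyl]-2,2-dimethyl-4H-1,3-dioxin-4-one | CC1(C)OC(=O)C=C(Cc2ccc(OC)c3c(OC)cc(C)cc23)O1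
F8 | step 14 | keto-dioxinone, γ-acylated F7 (benzylic carbon undefined) | CC1(C)OC(=O)C=C(O1)C(C(=O)C[C@@H](C)N(C(=O)OC)[C@H](C)C#C)c1ccc(OC)c2c(OC)cc(C)cc12
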